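C1 = quaternary fusion carbon (CH3; its face is β), C2/C3 = ring CH2CH2, C4 = carbinol carbon (isopropyl), C5 = fusion CH, C6 = CHOAr, C7 = CH2, C8 = C(CH3)=, C9 = CH=, C10 = CHOAng. Ring A = cyclopentane C1–C5, ring B = cycloheptene C1, C5–C10.
Enabling feature: ring B splits into a three-carbon arc C9–C10–C1 with oxygen on its central carbon C10 (a latent oxyallyl cation) and a four-carbon arc C5–C6–C7–C8 with oxygen on C6 (a latent 2-silyloxy-1,3-diene). C2–C3–C4 of ring A is a ready three-atom tether between the two arcs.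
Retrosynthesis: remove the C10 angelate and the C6 aroate, take the C10 carbinol and C8=C9 back to a saturated C10 ketone and the C6 carbinol back to a ketone. Then cut C8–C9 and C1–C5 together as an intramolecular (4+3) cycloaddition, which opens both rings to an acyclic C15 chain.
The chain is cut at C1–C10 (1-ethoxyvinyllithium + methyl ketone) and at C6–C7 (propenyl Grignard reagent + aldehyde). This leaves a C10 keto aldehyde, the ozonolysis product of (S)-terpinen-4-ol.
Forward: chain assembly (steps 1–6), rings A and B in one operation (step 7), then redox adjustment and two acylations on the periphery (steps 8–15).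
Stereochemistry: C4 comes from the chiral pool, C5 and C1 are relayed from C4 in the cycloaddition, C6 is set by hydride delivery directed by C4–OH, C10 by oxazaborolidine reagent control, and the Z-alkene arrives with angelic acid.
Key step: step 7

Assumption: (S)-(+)-terpinen-4-ol is used in enantiopure form; the enantiomeric purity of the target equals that of this material, because every later centre is relayed from C4.
Assumption: commercial 1-propenylmagnesium bromide contains both alkene isomers; the E isomer is drawn, a Z-enone equilibrates to E at the stage of 9, and C8 becomes trigonal again in step 12.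

Step 1
Reactants: 1 (S)-(+)-terpinen-4-ol
Product: 2 (S)-terpinen-4-ol triethylsilyl ether
Conditions: Et3SiOTf, 2,6-lutidine, CH2Cl2, 0 °C
Reagents that add atoms: triethylsilyl trifluoromethanesulfonate, CC[Si](CC)(CC)OS(=O)(=O)C(F)(F)F
Why: Silyl triflate silylation is the standard way to protect a hindered tertiary alcohol, it leaves the C4 stereocentre (the future 4β-OH) untouched, and the ether later prevents hemiketal formation with the C1 ketone, retro-aldol cleavage and triflation at C4–O.

Step 2
Reactants: 2 (S)-terpinen-4-ol triethylsilyl ether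
Product: 3 (3S)-6-oxo-3-(propan-2-yl)-3-(triethylsilyloxy)heptanal
Conditions: O3, CH2Cl2, −78 °C; then PPh3, −78 °C to rt
Reagents that add atoms: ozone, [O-][O+]=O
Why: Ozonolysis with reductive work-up cleaves the only C=C bond and turns the ring into the chain C6HO–C5–C4–C3–C2–C1(=O)CH3 under neutral conditions that spare the β-silyloxy aldehyde.

Step 3
Reactants: 3 (3S)-6-oxo-3-(propan-2-yl)-3-(triethylsilyloxy)heptanal; 4 (E)-prop-1-enylmagnesium bromide
Product: 5 (5S,8E)-7-hydroxy-5-(propan-2-yl)-5-(triethylsilyloxy)dec-8-en-2-one (both C7 epimers)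
Conditions: 4 (1.05 equiv), THF, −78 °C; H2O quench at −78 °C
Reagents that add atoms: none
Why: In this chemoselective Grignard 1,2-addition one equivalent of the alkenyl reagent takes the aldehyde much faster than the methyl ketone at −78 °C, the cold quench holds back O-to-O silyl migration, and the new carbinol centre (C6 of the target) is erased in step 5.

Step 4
Reactants: 5 (5S,8E)-7-hydroxy-5-(propan-2-yl)-5-(triethylsilyloxy)dec-8-en-2-one; 6 ethyl vinyl ether
Product: 8 (6S,9E)-2-ethoxy-3-methyl-6-(propan-2-yl)-6-(triethylsilyloxy)undeca-1,9-diene-3,8-diol (epimers at C3 and C8), via 1-ethoxyvinyllithium 7 (not isolated)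
Conditions: 6, t-BuLi, THF, −78 to 0 °C; then 5 (0.4 equiv), −78 °C; H2O quench at −78 °C
Reagents that add atoms: none
Why: 1,2-Addition of an α-alkoxyvinyllithium (acyl anion equivalent) to the methyl ketone installs C10 and C9 as a tertiary 2-ethoxyallylic alcohol, the first equivalent only deprotonating the secondary hydroxyl, and the C1 carbinol epimers do not matter because C1 becomes planar in step 7.

Step 5
Reactants: 8 (6S,9E)-2-ethoxy-3-methyl-6-(propan-2-yl)-6-(triethylsilyloxy)undeca-1,9-diene-3,8-diol
Product: 9 (2E,6S)-10-ethoxy-9-hydroxy-9-methyl-6-(propan-2-yl)-6-(triethylsilyloxy)undeca-2,10-dien-4-one (both C9 epimers)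
Conditions: MnO2 (activated, excess), CH2Cl2, rt
Reagents that add atoms: none
Why: MnO2 oxidises only the allylic secondary alcohol, under neutral conditions that leave the tertiary alcohol, the acid-labile enol ether and the silyl ether intact.

Step 6
Reactants: 9 (2E,6S)-10-ethoxy-9-hydroxy-9-methyl-6-(propan-2-yl)-6-(triethylsilyloxy)undeca-2,10-dien-4-one
Product: 10 (2E,4Z,6R)-4-(tert-butyldimethylsilyloxy)-10-ethoxy-9-methyl-6-(propan-2-yl)-6-(triethylsilyloxy)undeca-2,4,10-trien-9-ol (both C9 epimers)
Conditions: LiN(iPr)2 (2.2 equiv), THF/DMPU, −78 °C; t-BuMe2SiCl, −78 to −30 °C; pH 7 buffer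
Reagents that add atoms: tert-butyldimethylsilyl chloride, CC(C)(C)[Si](C)(C)Cl
Why: Kinetic α′-deprotonation of an enone followed by O-silylation is the classical entry to 2-silyloxy-1,3-dienes, the very bulky C4 substituent enforces the Z geometry (C4 cis to OTBS and trans to C7), t-BuMe2SiCl leaves the hindered tertiary lithium alkoxide at C1 unsilylated, and the low temperature holds back E1cB loss of the β-silyloxy group.

Step 7
Reactants: 10 (2E,4Z,6R)-4-(tert-butyldimethylsilyloxy)-10-ethoxy-9-methyl-6-(propan-2-yl)-6-(triethylsilyloxy)undeca-2,4,10-trien-9-ol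
Product: 13 10-ethoxy-6-(tert-butyldimethylsilyloxy)-4β-(triethylsilyloxy)-5αH,8αH-dauca-6,9-diene, via 2-ethoxyallyl cation 11 (not isolated), via bicyclic oxocarbenium ion 12 (not isolated)
Conditions: Tf2O (1.1 equiv), 2,6-lutidine (3 equiv), CH2Cl2 (0.005 M), −78 to −40 °C; Et3N, then aq NaHCO3
Reagents that add atoms: none
Why: Proposed new method: Tf2O triflates the only free hydroxyl (C1–OH), the tertiary 2-ethoxyallylic triflate ionises at once to the planar cation 11 (C9–C10–C1), C5 of the silyl dienol ether bonds to C1 and C9 of the resulting ethyl enol ether bonds to C8 of the silyloxyallyl cation in a concerted-asynchronous or two-stage (4+3) cycloaddition, and 2,6-lutidine takes H9 from oxocarbenium ion 12 to give 13. The closest known reaction type is the intramolecular (4+3) cycloaddition of 2-alkoxyallyl cations, released from 2-alkoxyallylic alcohols with Tf2O/2,6-lutidine or from the corresponding sulfones with TiCl4, with butadienes and furans on a three-atom tether; new here is the 2-silyloxydiene as four-carbon partner, whose two bond formations are modelled by the SN1 α-tert-alkylation of silyl enol ethers and the Mukaiyama–Michael addition. Ring A closes in the 5-(enolexo)-exo-trig mode (C5=C6 and C1=C10 both stay outside the new ring) and ring B in the 7-(enolendo)-endo-trig mode at C8 (C7=C8 and C9=C10 both lie inside the ring). C5 is set by the C4 stereocentre through A(1,3) strain in the Z enol ether (OSiEt3 in the alkene plane next to OTBS, isopropyl turned away, the C3 tether bringing C1 to the opposite face, so that C6 ends cis to C4–O and H5 cis to isopropyl), C1 by the extended (exo) arrangement in which the bulky C10(OEt)=C9 arm turns away from C6–OTBS and only CH3 lies over the diene (CH3 trans to H5, trans-fused rings), and C8 by suprafacial addition to the E-propenyl unit (CH3 β), a centre that step 12 erases. The step needs ionisation at C1 and not at the equally tertiary and allylic C4–O, secured by activating a free OH in a buffered medium without Lewis acid while C4–O is a silyl ether; it needs C–C bonding to outrun proton loss from 11 and reversible capture by the C4 ether oxygen, secured by the high nucleophilicity of the silyl enol ether and the five-membered transition state; and it needs closure at C8 rather than at C6 ((3+2) mode), favoured because C6 is a hindered ketone-type oxocarbenium carbon to which enol ethers add in the 1,4 sense. Both C1 epimers of 10 converge on the same cation, so the mixture from step 4 is funnelled into one product.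

Step 8
Reactants: 13 10-ethoxy-6-(tert-butyldimethylsilyloxy)-4β-(triethylsilyloxy)-5αH,8αH-dauca-6,9-diene
Product: 14 4β-hydroxy-5αH,8αH-daucane-6,10-dione
Conditions: 48% aq HF, MeCN, 0 °C to rt
Reagents that add atoms: water, O
Why: Aqueous acid hydrolyses both enol ethers (protonation at C9 and C7) and fluoride removes the tertiary triethylsilyl ether in one operation, without base that could trigger retro-aldol cleavage or epimerise C5.

Step 9
Reactants: 14 4β-hydroxy-5αH,8αH-daucane-6,10-dione
Product: 15 4β,6α-dihydroxy-5αH,8αH-daucan-10-one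
Conditions: Me4NBH(OAc)3, MeCN/AcOH (1:1), −25 °C
Reagents that add atoms: none
Why: In the Evans–Saksena reduction the C4–OH exchanges onto boron and delivers hydride intramolecularly through a six-membered transition state to the β face of the C6 ketone (6α-OH, anti 1,3-diol), while the undirected and neopentylic C10 ketone is inert to triacetoxyborohydride.

Step 10
Reactants: 16 4-hydroxybenzoic acid
Product: 18 4-(tert-butyldimethylsilyloxy)benzoic acid, via bis-silyl derivative 17 (not isolated)
Conditions: t-BuMe2SiCl (2.3 equiv), imidazole, DMF, rt; then AcOH/THF/H2O, rt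
Reagents that add atoms: tert-butyldimethylsilyl chloride, CC(C)(C)[Si](C)(C)Cl
Why: Exhaustive silylation followed by selective solvolysis of the far more labile silyl ester is the standard route to a phenol-protected hydroxybenzoic acid.

Step 11
Reactants: 15 4β,6α-dihydroxy-5αH,8αH-daucan-10-one; 18 4-(tert-butyldimethylsilyloxy)benzoic acid
Product: 19 6α-[4-(tert-butyldimethylsilyloxy)benzoyloxy]-4β-hydroxy-5αH,8αH-daucan-10-one
Conditions: N,N'-dicyclohexylcarbodiimide, 4-(dimethylamino)pyridine, CH2Cl2, rt to 40 °C
Reagents that add atoms: none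
Why: Steglich esterification acylates the only secondary hydroxyl with retention at C6, the tertiary C4–OH being inert and any transannular C6–O/C10 hemiketal draining through its open form.

Step 12
Reactants: 19 6α-[4-(tert-butyldimethylsilyloxy)benzoyloxy]-4β-hydroxy-5αH,8αH-daucan-10-one
Product: 20 6α-[4-(tert-butyldimethylsilyloxy)benzoyloxy]-4β-hydroxydauc-8-en-10-one
Conditions: 2-iodoxybenzoic acid (IBX), 4-methoxypyridine N-oxide, DMSO, 25–40 °C
Reagents that add atoms: none
Why: IBX dehydrogenation of a ketone runs through its enol, and since C1 is quaternary the unsaturation can develop only towards C9–C8, which turns the C8–C9 bond into the trisubstituted alkene, erases C8 and avoids the base that could expel the C6 aroate by vinylogous E1cB elimination.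

Step 13
Reactants: 20 6α-[4-(tert-butyldimethylsilyloxy)benzoyloxy]-4β-hydroxydauc-8-en-10-one
Product: 21 6α-[4-(tert-butyldimethylsilyloxy)benzoyloxy]dauc-8-ene-4β,10α-diol
Conditions: (3aS)-1-methyl-3,3-diphenyltetrahydro-1H,3H-pyrrolo[1,2-c][1,3,2]oxazaborole (0.5 equiv), catecholborane (2.5 equiv), toluene, −78 to −40 °C; then aq NaHCO3
Reagents that add atoms: none
Why: In the Corey–Bakshi–Shibata reduction the S oxazaborolidine binds the C10 carbonyl through the lone pair on the side of the small C9H= flank, away from quaternary C1, and so delivers hydride to the β face (the sense that turns acetophenone into the R alcohol), a trajectory also staggered anti to the C1–C5 bond, which should give the 10α (R) allylic alcohol by clean 1,2-reduction.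

Step 14
Reactants: 21 6α-[4-(tert-butyldimethylsilyloxy)benzoyloxy]dauc-8-ene-4β,10α-diol; 22 angelic acid
Product: 24 10α-angeloyloxy-6α-[4-(tert-butyldimethylsilyloxy)benzoyloxy]dauc-8-en-4β-ol, via angelic 2,4,6-trichlorobenzoic anhydride 23 (not isolated)
Conditions: 22, 2,4,6-trichlorobenzoyl chloride, Et3N, toluene, rt; then 21, 80 °C
Reagents that add atoms: none
Why: Yamaguchi-type mixed-anhydride acylation is the established isomerisation-free route to angelates, because the alcohol attacks the unhindered angeloyl carbonyl of 23, no nucleophilic catalyst is present that could add to the Z-alkene and turn it into the tiglate, the tertiary C4–OH is inert, and C10 keeps its configuration since its C–O bond is not broken.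

Step 15
Reactants: 24 10α-angeloyloxy-6α-[4-(tert-butyldimethylsilyloxy)benzoyloxy]dauc-8-en-4β-ol
Product: 25 CNP0273650.2, 10α-angeloyloxy-6α-(4-hydroxybenzoyloxy)dauc-8-en-4β-ol
Conditions: Et3N·3HF, THF, rt
Reagents that add atoms: none
Why: Fluoride cleaves the activated aryl silyl ether under nearly neutral conditions that touch neither of the two esters, the Z-alkene or the allylic C10–O bond.

Compound list
1 | (S)-(+)-terpinen-4-ol, (1S)-4-methyl-1-(propan-2-yl)cyclohex-3-en-1-ol | CC1=CC[C@](O)(C(C)C)CC1 | starting material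
2 | (S)-terpinen-4-ol triethylsilyl ether | CC1=CC[C@](O[Si](CC)(CC)CC)(C(C)C)CC1 | intermediate
3 | (3S)-6-oxo-3-(propan-2-yl)-3-(triethylsilyloxy)heptanal | CC(=O)CC[C@@](O[Si](CC)(CC)CC)(C(C)C)CC=O | intermediate
4 | (E)-prop-1-enylmagnesium bromide | C/C=C/[Mg]Br | starting material
5 | (5S,8E)-7-hydroxy-5-(propan-2-yl)-5-(triethylsilyloxy)dec-8-en-2-one, both C7 epimers | CC(=O)CC[C@@](O[Si](CC)(CC)CC)(C(C)C)CC(O)/C=C/C | intermediate
6 | ethyl vinyl ether | C=COCC | starting material
7 | 1-ethoxyvinyllithium (not isolated) | [Li]C(=C)OCC | intermediate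
8 | (6S,9E)-2-ethoxy-3-methyl-6-(propan-2-yl)-6-(triethylsilyloxy)undeca-1,9-diene-3,8-diol, epimers at C3 and C8 | C=C(OCC)C(C)(O)CC[C@@](O[Si](CC)(CC)CC)(C(C)C)CC(O)/C=C/C | intermediate
9 | (2E,6S)-10-ethoxy-9-hydroxy-9-methyl-6-(propan-2-yl)-6-(triethylsilyloxy)undeca-2,10-dien-4-one, both C9 epimers | C=C(OCC)C(C)(O)CC[C@@](O[Si](CC)(CC)CC)(C(C)C)CC(=O)/C=C/C | intermediate
10 | (2E,4Z,6R)-4-(tert-butyldimethylsilyloxy)-10-ethoxy-9-methyl-6-(propan-2-yl)-6-(triethylsilyloxy)undeca-2,4,10-trien-9-ol, both C9 epimers | C=C(OCC)C(C)(O)CC[C@@](O[Si](CC)(CC)CC)(C(C)C)/C=C(/C=C/C)O[Si](C)(C)C(C)(C)C | intermediate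
11 | 2-ethoxyallyl cation C9–C10–C1 carrying the tethered silyloxydiene (not isolated) | C=C(OCC)[C+](C)CC[C@@](O[Si](CC)(CC)CC)(C(C)C)/C=C(/C=C/C)O[Si](C)(C)C(C)(C)C | intermediate
12 | trans-fused bicyclic C10 O-ethyl oxocarbenium ion (not isolated) | CC[O+]=C1C[C@@H](C)C=C(O[Si](C)(C)C(C)(C)C)[C@@H]2[C@]1(C)CC[C@@]2(O[Si](CC)(CC)CC)C(C)C | intermediate
13 | 10-ethoxy-6-(tert-butyldimethylsilyloxy)-4β-(triethylsilyloxy)-5αH,8αH-dauca-6,9-diene | CCOC1=C[C@@H](C)C=C(O[Si](C)(C)C(C)(C)C)[C@@H]2[C@]1(C)CC[C@@]2(O[Si](CC)(CC)CC)C(C)C | intermediate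
14 | 4β-hydroxy-5αH,8αH-daucane-6,10-dione | O=C1C[C@@H](C)CC(=O)[C@@H]2[C@]1(C)CC[C@@]2(O)C(C)C | intermediate
15 | 4β,6α-dihydroxy-5αH,8αH-daucan-10-one | O=C1C[C@@H](C)C[C@H](O)[C@@H]2[C@]1(C)CC[C@@]2(O)C(C)C | intermediate
16 | 4-hydroxybenzoic acid | O=C(O)c1ccc(O)cc1 | starting material
17 | tert-butyldimethylsilyl 4-(tert-butyldimethylsilyloxy)benzoate (not isolated) | CC(C)(C)[Si](C)(C)OC(=O)c1ccc(O[Si](C)(C)C(C)(C)C)cc1 | intermediate
18 | 4-(tert-butyldimethylsilyloxy)benzoic acid | O=C(O)c1ccc(O[Si](C)(C)C(C)(C)C)cc1 | intermediate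
19 | 6α-[4-(tert-butyldimethylsilyloxy)benzoyloxy]-4β-hydroxy-5αH,8αH-daucan-10-one | O=C1C[C@@H](C)C[C@H](OC(=O)c3ccc(O[Si](C)(C)C(C)(C)C)cc3)[C@@H]2[C@]1(C)CC[C@@]2(O)C(C)C | intermediate
20 | 6α-[4-(tert-butyldimethylsilyloxy)benzoyloxy]-4β-hydroxydauc-8-en-10-one | O=C1C=C(C)C[C@H](OC(=O)c3ccc(O[Si](C)(C)C(C)(C)C)cc3)[C@@H]2[C@]1(C)CC[C@@]2(O)C(C)C | intermediate
21 | 6α-[4-(tert-butyldimethylsilyloxy)benzoyloxy]dauc-8-ene-4β,10α-diol | O[C@@H]1C=C(C)C[C@H](OC(=O)c3ccc(O[Si](C)(C)C(C)(C)C)cc3)[C@@H]2[C@]1(C)CC[C@@]2(O)C(C)C | intermediate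
22 | angelic acid, (Z)-2-methylbut-2-enoic acid | C/C=C(/C)C(=O)O | starting material
23 | angelic 2,4,6-trichlorobenzoic anhydride (not isolated) | C/C=C(/C)C(=O)OC(=O)c1c(Cl)cc(Cl)cc1Cl | intermediate
24 | 10α-angeloyloxy-6α-[4-(tert-butyldimethylsilyloxy)benzoyloxy]dauc-8-en-4β-ol | C/C=C(/C)C(=O)O[C@@H]1C=C(C)C[C@H](OC(=O)c3ccc(O[Si](C)(C)C(C)(C)C)cc3)[C@@H]2[C@]1(C)CC[C@@]2(O)C(C)C | intermediate
25 | CNP0273650.2, 10α-angeloyloxy-6α-(4-hydroxybenzoyloxy)dauc-8-en-4β-ol, azulene locants (3R,3aS,4S,8R,8aS) | C/C=C(/C)C(=O)O[C@@H]1C=C(C)C[C@H](OC(=O)c2ccc(O)cc2)[C@@H]2[C@]1(C)CC[C@@]2(O)C(C)C | target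

Total step count: 15. Longest linear sequence: 14 (steps 1–9 and 11–15, from 1 to 25).

Steps most likely to fail

Step 7 (labelled step). The cation may be lost before it bonds to carbon, through proton loss to a 2-ethoxydiene or capture by the C4 ether oxygen with desilylation. The second bond may also close at C6 instead of C8, or the compact arrangement may compete and invert C1 relative to C4. The fallback uses known reaction types only and runs from 9 back to 20. It takes the C6 oxygen out of the diene, so that the cycloaddition falls into its documented substrate class, and puts the oxygen back afterwards.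
- Kinetic enolisation of 9 (LiN(iPr)2, 2.2 equiv) and trapping with PhNTf2 should give the (Z)-dienyl triflate F1.
- Palladium-catalysed formate hydrogenolysis (Pd(OAc)2, PPh3, HCO2H, n-Bu3N, DMF) should then give the (E,E)-diene carbinol F2.
- Tf2O/2,6-lutidine at −78 °C followed by work-up with 1 M HCl/THF should give the trans-fused 4β-(triethylsilyloxy)-5αH,8αH-dauc-6-en-10-one F3.
- IBX dehydrogenation leads to the 4β-(triethylsilyloxy)dauca-6,8-dien-10-one F4.
- mCPBA epoxidises the distal, more electron-rich C6=C7 bond from the α face, opposite the axial C1 methyl group and the C4 silyl ether, to the 6α,7α-epoxide F5.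
- Hydrogenolysis of this alkenyl epoxide (Pd2(dba)3·CHCl3, n-Bu3P, HCO2H, Et3N, dioxane) places hydride on C7 and leaves the 6α-hydroxy-4β-(triethylsilyloxy)dauc-8-en-10-one F6.
- Aqueous HF frees the 4β,6α-dihydroxydauc-8-en-10-one F7, and Steglich esterification with 18 at its only secondary hydroxyl returns to 20.

Step 13. Facial selectivity may be poor if the inherent preference of the enone is for hydride attack on the α face, anti to the axial C1 methyl group, and works against the catalyst. The fallback runs from 20 to 24 and uses that preference instead of fighting it. Luche reduction (NaBH4, CeCl3·7H2O, MeOH, −78 °C) should give the 10β-alcohol F8. Mitsunobu esterification with angelic acid 22 (PPh3, diisopropyl azodicarboxylate, toluene, 0 °C to rt) then inverts C10, the carboxylate entering from the open α face, and gives 24 directly, so that 21 and step 14 are bypassed.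

Step 14. Acylation of the axial, neopentylic allylic alcohol may be so slow that Z-to-E isomerisation of the angeloyl unit or ionisation of the allylic C10–O bond takes over. The fallback runs from 21 to 24 and builds the Z-alkene on the ester instead of transferring it. Steglich acylation with 2-[bis(2,2,2-trifluoroethoxy)phosphoryl]propanoic acid, which can be forced with 4-(dimethylamino)pyridine because nothing can isomerise, should give the 10α-phosphonopropanoate F9. Still–Gennari olefination with acetaldehyde (KN(SiMe3)2, 18-crown-6, THF, −78 °C) then gives the Z-configured angelate 24.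

Further compounds
F1 | step 7 | (2E,4Z,6R)-10-ethoxy-9-hydroxy-9-methyl-6-(propan-2-yl)-6-(triethylsilyloxy)undeca-2,4,10-trien-4-yl trifluoromethanesulfonate | C=C(OCC)C(C)(O)CC[C@@](O[Si](CC)(CC)CC)(C(C)C)/C=C(/C=C/C)OS(=O)(=O)C(F)(F)F
F2 | step 7 | (7E,9E)-2-ethoxy-3-methyl-6-(propan-2-yl)-6-(triethylsilyloxy)undeca-1,7,9-trien-3-ol, C6 configured as in 10 | C=C(OCC)C(C)(O)CC[C@@](O[Si](CC)(CC)CC)(C(C)C)/C=C/C=C/C
F3 | step 7 | 4β-(triethylsilyloxy)-5αH,8αH-dauc-6-en-10-one | O=C1C[C@@H](C)C=C[C@@H]2[C@]1(C)CC[C@@]2(O[Si](CC)(CC)CC)C(C)C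
F4 | step 7 | 4β-(triethylsilyloxy)-5αH-dauca-6,8-dien-10-one | O=C1C=C(C)C=C[C@@H]2[C@]1(C)CC[C@@]2(O[Si](CC)(CC)CC)C(C)C
F5 | step 7 | 6α,7α-epoxy-4β-(triethylsilyloxy)-5αH-dauc-8-en-10-one | O=C1C=C(C)[C@@H]3O[C@@H]3[C@@H]2[C@]1(C)CC[C@@]2(O[Si](CC)(CC)CC)C(C)C
F6 | step 7 | 6α-hydroxy-4β-(triethylsilyloxy)dauc-8-en-10-one | O=C1C=C(C)C[C@H](O)[C@@H]2[C@]1(C)CC[C@@]2(O[Si](CC)(CC)CC)C(C)C
F7 | step 7 | 4β,6α-dihydroxydauc-8-en-10-one | O=C1C=C(C)C[C@H](O)[C@@H]2[C@]1(C)CC[C@@]2(O)C(C)C
F8 | step 13 | 6α-[4-(tert-butyldimethylsilyloxy)benzoyloxy]dauc-8-ene-4β,10β-diol | O[C@H]1C=C(C)C[C@H](OC(=O)c3ccc(O[Si](C)(C)C(C)(C)C)cc3)[C@@H]2[C@]1(C)CC[C@@]2(O)C(C)C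
F9 | step 14 | 10α-{2-[bis(2,2,2-trifluoroethoxy)phosphoryl]propanoyloxy}-6α-[4-(tert-butyldimethylsilyloxy)benzoyloxy]dauc-8-en-4β-ol, both epimers at the phosphonate carbon | CC(C(=O)O[C@@H]1C=C(C)C[C@H](OC(=O)c3ccc(O[Si](C)(C)C(C)(C)C)cc3)[C@@H]2[C@]1(C)CC[C@@]2(O)C(C)C)P(=O)(OCC(F)(F)F)OCC(F)(F)F
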